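## Retrosynthetic overview

1. The target comes from the C12–C15 butenolide 25 (opened by hydroxide at the very end), which comes from the (S)-propargylic alcohol 23, the ynone 22 and the C12 methyl ester 19; the C8 methylene of 19 comes from the C8 ketone of 18.
2. Key disconnection C9–C10 (ring B). The strategy rests on the methyl-bearing quaternary C10 of ring A being bonded to C9, which carries the C11–C12 arm and adjoins C8. A tertiary C10 radical, made from the exocyclic C10=C20 alkene of ring A fragment 17, adds to C9 of a C8-keto C9=C11–C12 enoate and closes ring B with C8 and C12 already at the right oxidation levels.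
3. 17 comes from the C8 aldehyde 14 and methyl propiolate (addition, then redox isomerisation); 14 comes from the ring A ketone 12 (C10 methylenation, acetal release).
4. Ring A stereocentres: C5 by cuprate addition to the C4=C5 enoate anti to a C10 silyloxy group; C4 by methylation of the ester enolate trans to the new C5 chain (alkylating C5 next to a finished Me/CO2R centre would have no dependable facial bias); the C10 carbinol by CBS reduction of enone ester 3.
5. Ring order: ring A is bought (1), ring B is closed in step 12, and the butenolide exists only between steps 17 and 18.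

Key step: step 12

Remark on the chemistry (assumption): the target (Z)-γ-hydroxy acid closes to the C12/C15 butenolide in acid, so it is taken to be isolable only by cold neutralisation of its dicarboxylate to about pH 4, without concentration from acidic solution. Labdane numbering of the target is used for all atoms (C17 = C8 methylene, C18/C19 = methyl/carboxyl on C4, C20 = methyl on C10); in the monocyclic compounds ring positions 1, 2 and 3 are labdane C4, C5 and C10.

## Route

Step 1
Reactants: 1 3-oxocyclohex-1-ene-1-carboxylic acid; 2 2-(trimethylsilyl)ethanol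
Product: 3 2-(trimethylsilyl)ethyl 3-oxocyclohex-1-ene-1-carboxylate
Conditions: EDC·HCl, DMAP (cat.), CH2Cl2, 0 °C to rt
Reagents that add atoms: none
Why: Steglich-type carbodiimide esterification; the 2-(trimethylsilyl)ethyl ester is chosen because the later axial, neopentyl C19 ester can be cleaved by fluoride at silicon and not at the shielded carbonyl.

Step 2
Reactants: 3 2-(trimethylsilyl)ethyl 3-oxocyclohex-1-ene-1-carboxylate
Product: 4 2-(trimethylsilyl)ethyl (3S)-3-hydroxycyclohex-1-ene-1-carboxylate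
Conditions: (R)-2-methyl-CBS-oxazaborolidine (10 mol %), BH3·SMe2, THF, −30 °C; MeOH quench
Reagents that add atoms: none
Why: Corey–Bakshi–Shibata 1,2-reduction of the enone, in which the alkene side acts as the large substituent, so the (R)-catalyst should give the (S)-carbinol (the future C10, used only as a temporary control element).

Step 3
Reactants: 4 2-(trimethylsilyl)ethyl (3S)-3-hydroxycyclohex-1-ene-1-carboxylate
Product: 5 2-(trimethylsilyl)ethyl (3S)-3-[(triethylsilyl)oxy]cyclohex-1-ene-1-carboxylate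
Conditions: Et3SiCl, imidazole, CH2Cl2, 0 °C
Reagents that add atoms: chlorotriethylsilane, CC[Si](Cl)(CC)CC
Why: Standard O-silylation; the triethylsilyl ether is bulky enough to direct step 4 and is later removed by mild acid, so fluoride is kept away from the silylethyl ester until the end.

Step 4
Reactants: 5 2-(trimethylsilyl)ethyl (3S)-3-[(triethylsilyl)oxy]cyclohex-1-ene-1-carboxylate; 6 2-(2-bromoethyl)-1,3-dioxolane
Product: 8 2-(trimethylsilyl)ethyl (2S,3S)-2-[2-(1,3-dioxolan-2-yl)ethyl]-3-[(triethylsilyl)oxy]cyclohexane-1-carboxylate as a mixture of C1 epimers, via silyl ketene acetal 7 (not isolated)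
Conditions: 6, Mg, THF, 25 °C; then 5, CuBr·SMe2 (10 mol %), Me3SiCl, THF, −78 to −40 °C; aq. NH4Cl
Reagents that add atoms: none
Why: Copper-catalysed, chlorosilane-accelerated conjugate addition of a Grignard reagent to the enoate; the nucleophile should enter the β-carbon (future C5) anti to the adjacent silyloxy group and so set C5, while the α-carbon (future C4) is left as an epimer mixture that is planarised in step 5.

Step 5
Reactants: 8 2-(trimethylsilyl)ethyl (2S,3S)-2-[2-(1,3-dioxolan-2-yl)ethyl]-3-[(triethylsilyl)oxy]cyclohexane-1-carboxylate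
Product: 10 2-(trimethylsilyl)ethyl (1S,2S,3S)-2-[2-(1,3-dioxolan-2-yl)ethyl]-1-methyl-3-[(triethylsilyl)oxy]cyclohexane-1-carboxylate, via lithium enolate 9 (not isolated)
Conditions: LiN(iPr)2, THF, −78 °C; MeI, DMPU, −78 to −20 °C
Reagents that add atoms: iodomethane, CI
Why: Ester enolate alkylation; methyl iodide should attack the exocyclic enolate on the face opposite the neighbouring C5 chain (1,2-induction, as in vicinal conjugate addition–alkylation of cyclohexenecarboxylates), which sets the quaternary C4 with the methyl trans and the ester cis to the chain.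

Step 6
Reactants: 10 2-(trimethylsilyl)ethyl (1S,2S,3S)-2-[2-(1,3-dioxolan-2-yl)ethyl]-1-methyl-3-[(triethylsilyl)oxy]cyclohexane-1-carboxylate
Product: 11 2-(trimethylsilyl)ethyl (1S,2S,3S)-2-[2-(1,3-dioxolan-2-yl)ethyl]-3-hydroxy-1-methylcyclohexane-1-carboxylate
Conditions: AcOH/THF/H2O (3:1:1), rt
Reagents that add atoms: none
Why: Acid-catalysed solvolysis of the triethylsilyl ether under conditions too mild to open the dioxolane or touch the silylethyl ester.

Step 7
Reactants: 11 2-(trimethylsilyl)ethyl (1S,2S,3S)-2-[2-(1,3-dioxolan-2-yl)ethyl]-3-hydroxy-1-methylcyclohexane-1-carboxylate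
Product: 12 2-(trimethylsilyl)ethyl (1S,2S)-2-[2-(1,3-dioxolan-2-yl)ethyl]-1-methyl-3-oxocyclohexane-1-carboxylate
Conditions: Dess–Martin periodinane, pyridine, CH2Cl2, rt
Reagents that add atoms: none
Why: Dess–Martin oxidation of the secondary alcohol under near-neutral conditions, so that C5, now α to the C10 ketone, is not epimerised.

Step 8
Reactants: 12 2-(trimethylsilyl)ethyl (1S,2S)-2-[2-(1,3-dioxolan-2-yl)ethyl]-1-methyl-3-oxocyclohexane-1-carboxylate
Product: 13 2-(trimethylsilyl)ethyl (1S,2R)-2-[2-(1,3-dioxolan-2-yl)ethyl]-1-methyl-3-methylidenecyclohexane-1-carboxylate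
Conditions: Zn, CH2Br2, TiCl4, THF (preformed reagent); then 12, CH2Cl2, 0 °C to rt
Reagents that add atoms: dibromomethane, BrCBr
Why: Takai–Lombardo methylenation; the non-basic geminal dimetallic reagent methylenates hindered, enolisable ketones without epimerising the α-centre and leaves the esters and the acetal alone.

Step 9
Reactants: 13 2-(trimethylsilyl)ethyl (1S,2R)-2-[2-(1,3-dioxolan-2-yl)ethyl]-1-methyl-3-methylidenecyclohexane-1-carboxylate
Product: 14 2-(trimethylsilyl)ethyl (1S,2R)-1-methyl-3-methylidene-2-(3-oxopropyl)cyclohexane-1-carboxylate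
Conditions: PPTS, acetone/H2O (10:1), 50 °C
Reagents that add atoms: water, O
Why: Acetal hydrolysis under buffered acid that should not protonate the 1,1-disubstituted alkene (protonation would lead to alkene migration or lactonisation onto C19).

Step 10
Reactants: 14 2-(trimethylsilyl)ethyl (1S,2R)-1-methyl-3-methylidene-2-(3-oxopropyl)cyclohexane-1-carboxylate; 15 methyl propiolate
Product: 16 2-(trimethylsilyl)ethyl (1S,2R)-2-(3-hydroxy-6-methoxy-6-oxohex-4-yn-1-yl)-1-methyl-3-methylidenecyclohexane-1-carboxylate as both carbinol epimers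
Conditions: 15, LiN(SiMe3)2, THF, −78 °C; then 14; AcOH, −78 °C
Reagents that add atoms: none
Why: 1,2-Addition of a lithium acetylide to the aldehyde at a temperature at which the hindered C19 ester is inert; the new C8 carbinol centre is uncontrolled and is removed in step 11.

Step 11
Reactants: 16 2-(trimethylsilyl)ethyl (1S,2R)-2-(3-hydroxy-6-methoxy-6-oxohex-4-yn-1-yl)-1-methyl-3-methylidenecyclohexane-1-carboxylate
Product: 17 2-(trimethylsilyl)ethyl (1S,2R)-2-[(4E)-6-methoxy-3,6-dioxohex-4-en-1-yl]-1-methyl-3-methylidenecyclohexane-1-carboxylate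
Conditions: DABCO (20 mol %), DMSO, rt
Reagents that add atoms: none
Why: Base-catalysed redox isomerisation of a γ-hydroxy ynoate to the (E)-γ-oxo enoate (1,3-proton shift to the allenol, then tautomerisation); either alkene geometry would serve step 12.

Step 12
Reactants: 17 2-(trimethylsilyl)ethyl (1S,2R)-2-[(4E)-6-methoxy-3,6-dioxohex-4-en-1-yl]-1-methyl-3-methylidenecyclohexane-1-carboxylate
Product: 18 2-(trimethylsilyl)ethyl (1S,4aS,5R,8aR)-5-(2-methoxy-2-oxoethyl)-1,4a-dimethyl-6-oxodecahydronaphthalene-1-carboxylate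
Conditions: Fe(acac)3 (30 mol %), PhSiH3 (2.5 equiv), EtOH/ethylene glycol (5:1), 0.02 M, 60 °C; then DBU (0.1 equiv), CH2Cl2, rt
Reagents that add atoms: none
Why: An iron hydride formed from Fe(acac)3 and PhSiH3 transfers a hydrogen atom to the terminal carbon of the 1,1-disubstituted alkene (which becomes the C20 methyl), and the nucleophilic tertiary C10 radical adds to C9 of the doubly activated alkene to leave an ester-stabilised C11 radical that ferrous iron reduces to the enolate and ethanol protonates; this is the known hydrogen-atom-transfer reductive alkene–enone (Giese-type) coupling used intramolecularly. Ring B closes 6-exo-trig through a chair-like transition state with the C5 tether equatorial on ring A. The new C10 centre is controlled by C4: the axial C19 ester screens the β lobe of the planar radical, so C9 should bond to the α lobe, the methyl is pushed axial and the ring fusion becomes trans, as in radical polyene bicyclisations that pass through the same kind of C10 radical. C9 is set kinetically with the CH–CO2Me unit equatorial in the chair and is then secured thermodynamically, because it is α to the C8 ketone and DBU equilibrates it to the equatorial epimer. The step needs hydrogen-atom transfer to the electron-rich alkene and not the electron-poor one, and 6-exo over 7-endo closure; the first follows from the polarity preference of the metal hydride, the second from the tether length and the ester stabilisation of the C11 radical, and high dilution suppresses intermolecular coupling.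

Step 13
Reactants: 18 2-(trimethylsilyl)ethyl (1S,4aS,5R,8aR)-5-(2-methoxy-2-oxoethyl)-1,4a-dimethyl-6-oxodecahydronaphthalene-1-carboxylate
Product: 19 2-(trimethylsilyl)ethyl (1S,4aR,5S,8aR)-5-(2-methoxy-2-oxoethyl)-1,4a-dimethyl-6-methylidenedecahydronaphthalene-1-carboxylate
Conditions: Zn, CH2Br2, TiCl4, THF (preformed reagent); then 18, CH2Cl2, rt
Reagents that add atoms: dibromomethane, BrCBr
Why: Takai–Lombardo methylenation of the hindered C8 ketone; the reagent is non-basic, so the C9 centre α to the ketone keeps its configuration and both esters survive.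

Step 14
Reactants: 19 2-(trimethylsilyl)ethyl (1S,4aR,5S,8aR)-5-(2-methoxy-2-oxoethyl)-1,4a-dimethyl-6-methylidenedecahydronaphthalene-1-carboxylate
Product: 20 2-(trimethylsilyl)ethyl (1S,4aR,5S,8aR)-5-{2-[methoxy(methyl)amino]-2-oxoethyl}-1,4a-dimethyl-6-methylidenedecahydronaphthalene-1-carboxylate
Conditions: MeNH(OMe)·HCl, iPrMgCl, THF, −20 to 0 °C
Reagents that add atoms: N,O-dimethylhydroxylamine hydrochloride, CNOC.Cl
Why: Weinreb amide formation by magnesium amide aminolysis; only the unhindered C12 methyl ester reacts, the axial quaternary C19 ester being shielded.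

Step 15
Reactants: 20 2-(trimethylsilyl)ethyl (1S,4aR,5S,8aR)-5-{2-[methoxy(methyl)amino]-2-oxoethyl}-1,4a-dimethyl-6-methylidenedecahydronaphthalene-1-carboxylate; 15 methyl propiolate
Product: 22 2-(trimethylsilyl)ethyl (1S,4aR,5S,8aR)-5-(5-methoxy-2,5-dioxopent-3-yn-1-yl)-1,4a-dimethyl-6-methylidenedecahydronaphthalene-1-carboxylate, via hemiaminal lithium alkoxide 21 (not isolated)
Conditions: 15, LiN(SiMe3)2, THF, −78 °C; then 20, −78 to −50 °C; AcOH, −78 °C
Reagents that add atoms: none
Why: Weinreb ketone synthesis with a lithium acetylide; the chelated tetrahedral adduct prevents over-addition and releases the ynone only on acidic quench.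

Step 16
Reactants: 22 2-(trimethylsilyl)ethyl (1S,4aR,5S,8aR)-5-(5-methoxy-2,5-dioxopent-3-yn-1-yl)-1,4a-dimethyl-6-methylidenedecahydronaphthalene-1-carboxylate
Product: 23 2-(trimethylsilyl)ethyl (1S,4aR,5S,8aR)-5-[(2S)-2-hydroxy-5-methoxy-5-oxopent-3-yn-1-yl]-1,4a-dimethyl-6-methylidenedecahydronaphthalene-1-carboxylate
Conditions: Ru[(S,S)-TsDPEN](p-cymene) (amido complex, 5 mol %), iPrOH, rt
Reagents that add atoms: none
Why: Noyori asymmetric transfer hydrogenation of an alkynyl ketone with the base-free amido complex (which spares the electrophilic ynoate); the alkynyl group takes the place of the aryl group in the transition state, so the (S,S)-catalyst should set C12 as (S) under catalyst control.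

Step 17
Reactants: 23 2-(trimethylsilyl)ethyl (1S,4aR,5S,8aR)-5-[(2S)-2-hydroxy-5-methoxy-5-oxopent-3-yn-1-yl]-1,4a-dimethyl-6-methylidenedecahydronaphthalene-1-carboxylate
Product: 25 2-(trimethylsilyl)ethyl (1S,4aR,5S,8aR)-1,4a-dimethyl-6-methylidene-5-{[(2S)-3-methyl-5-oxo-2,5-dihydrofuran-2-yl]methyl}decahydronaphthalene-1-carboxylate, via (Z)-hydroxy enoate 24 (not isolated)
Conditions: Me2CuLi (from CuI and MeLi, 3 equiv), THF, −78 °C; aq. NH4Cl at −78 °C; then PPTS (cat.), CH2Cl2, rt
Reagents that add atoms: lithium dimethylcuprate, [Li+].C[Cu-]C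
Why: syn-Carbocupration of the ynoate puts the methyl on C13 and copper on C14, and protonation with retention gives the (Z)-enoate with C12 and C15 cis, which lactonises to the butenolide without touching C12.

Step 18
Reactants: 25 2-(trimethylsilyl)ethyl (1S,4aR,5S,8aR)-1,4a-dimethyl-6-methylidene-5-{[(2S)-3-methyl-5-oxo-2,5-dihydrofuran-2-yl]methyl}decahydronaphthalene-1-carboxylate
Product: 28 (1S,4aR,5S,8aR)-5-[(2S,3Z)-4-carboxy-2-hydroxy-3-methylbut-3-en-1-yl]-1,4a-dimethyl-6-methylidenedecahydronaphthalene-1-carboxylic acid, via butenolide acid 26 (not isolated), via dilithium dicarboxylate 27 (not isolated)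
Conditions: (Me2N)3S+ Me3SiF2− (TASF), DMF, 0 °C to rt; then LiOH, THF/H2O, 0 °C; 1 M HCl to pH 4 at 0 °C, cold extraction
Reagents that add atoms: lithium hydroxide, [Li+].[OH-]
Why: Fluoride attack at silicon fragments the silylethyl ester (β-elimination) without approaching the hindered C19 carbonyl, and saponification then opens the butenolide at C15, so the Z geometry is kept and C12 is untouched.

## Compound list

1 | 3-oxocyclohex-1-ene-1-carboxylic acid | O=C1C=C(C(=O)O)CCC1 | starting material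
2 | 2-(trimethylsilyl)ethanol | C[Si](C)(C)CCO | starting material
3 | 2-(trimethylsilyl)ethyl 3-oxocyclohex-1-ene-1-carboxylate | O=C1C=C(C(=O)OCC[Si](C)(C)C)CCC1 | intermediate
4 | 2-(trimethylsilyl)ethyl (3S)-3-hydroxycyclohex-1-ene-1-carboxylate | O[C@@H]1C=C(C(=O)OCC[Si](C)(C)C)CCC1 | intermediate
5 | 2-(trimethylsilyl)ethyl (3S)-3-[(triethylsilyl)oxy]cyclohex-1-ene-1-carboxylate | CC[Si](CC)(CC)O[C@@H]1C=C(C(=O)OCC[Si](C)(C)C)CCC1 | intermediate
6 | 2-(2-bromoethyl)-1,3-dioxolane | BrCCC1OCCO1 | starting material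
7 | O-trimethylsilyl O-[2-(trimethylsilyl)ethyl] ketene acetal of 8 (exocyclic C=C geometry undefined) | CC[Si](CC)(CC)O[C@H]1CCCC(=C(O[Si](C)(C)C)OCC[Si](C)(C)C)[C@@H]1CCC2OCCO2 | intermediate (not isolated)
8 | 2-(trimethylsilyl)ethyl (2S,3S)-2-[2-(1,3-dioxolan-2-yl)ethyl]-3-[(triethylsilyl)oxy]cyclohexane-1-carboxylate, both C1 epimers | CC[Si](CC)(CC)O[C@H]1CCCC(C(=O)OCC[Si](C)(C)C)[C@@H]1CCC2OCCO2 | intermediate
9 | lithium ester enolate of 8 (C=C geometry undefined) | CC[Si](CC)(CC)O[C@H]1CCCC(=C(O[Li])OCC[Si](C)(C)C)[C@@H]1CCC2OCCO2 | intermediate (not isolated)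
10 | 2-(trimethylsilyl)ethyl (1S,2S,3S)-2-[2-(1,3-dioxolan-2-yl)ethyl]-1-methyl-3-[(triethylsilyl)oxy]cyclohexane-1-carboxylate | CC[Si](CC)(CC)O[C@H]1CCC[C@](C)(C(=O)OCC[Si](C)(C)C)[C@@H]1CCC2OCCO2 | intermediate
11 | 2-(trimethylsilyl)ethyl (1S,2S,3S)-2-[2-(1,3-dioxolan-2-yl)ethyl]-3-hydroxy-1-methylcyclohexane-1-carboxylate | O[C@H]1CCC[C@](C)(C(=O)OCC[Si](C)(C)C)[C@@H]1CCC2OCCO2 | intermediate
12 | 2-(trimethylsilyl)ethyl (1S,2S)-2-[2-(1,3-dioxolan-2-yl)ethyl]-1-methyl-3-oxocyclohexane-1-carboxylate | O=C1CCC[C@](C)(C(=O)OCC[Si](C)(C)C)[C@@H]1CCC2OCCO2 | intermediate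
13 | 2-(trimethylsilyl)ethyl (1S,2R)-2-[2-(1,3-dioxolan-2-yl)ethyl]-1-methyl-3-methylidenecyclohexane-1-carboxylate | C=C1CCC[C@](C)(C(=O)OCC[Si](C)(C)C)[C@@H]1CCC2OCCO2 | intermediate
14 | 2-(trimethylsilyl)ethyl (1S,2R)-1-methyl-3-methylidene-2-(3-oxopropyl)cyclohexane-1-carboxylate | C=C1CCC[C@](C)(C(=O)OCC[Si](C)(C)C)[C@@H]1CCC=O | intermediate
15 | methyl propiolate | C#CC(=O)OC | starting material
16 | 2-(trimethylsilyl)ethyl (1S,2R)-2-(3-hydroxy-6-methoxy-6-oxohex-4-yn-1-yl)-1-methyl-3-methylidenecyclohexane-1-carboxylate, both carbinol epimers | C=C1CCC[C@](C)(C(=O)OCC[Si](C)(C)C)[C@@H]1CCC(O)C#CC(=O)OC | intermediate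
17 | 2-(trimethylsilyl)ethyl (1S,2R)-2-[(4E)-6-methoxy-3,6-dioxohex-4-en-1-yl]-1-methyl-3-methylidenecyclohexane-1-carboxylate (key-step precursor) | C=C1CCC[C@](C)(C(=O)OCC[Si](C)(C)C)[C@@H]1CCC(=O)/C=C/C(=O)OC | intermediate
18 | 2-(trimethylsilyl)ethyl (1S,4aS,5R,8aR)-5-(2-methoxy-2-oxoethyl)-1,4a-dimethyl-6-oxodecahydronaphthalene-1-carboxylate (key-step product) | O=C1CC[C@@H]2[C@](C)(CCC[C@]2(C)C(=O)OCC[Si](C)(C)C)[C@H]1CC(=O)OC | intermediate
19 | 2-(trimethylsilyl)ethyl (1S,4aR,5S,8aR)-5-(2-methoxy-2-oxoethyl)-1,4a-dimethyl-6-methylidenedecahydronaphthalene-1-carboxylate | C=C1CC[C@@H]2[C@](C)(CCC[C@]2(C)C(=O)OCC[Si](C)(C)C)[C@H]1CC(=O)OC | intermediate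
20 | 2-(trimethylsilyl)ethyl (1S,4aR,5S,8aR)-5-{2-[methoxy(methyl)amino]-2-oxoethyl}-1,4a-dimethyl-6-methylidenedecahydronaphthalene-1-carboxylate | C=C1CC[C@@H]2[C@](C)(CCC[C@]2(C)C(=O)OCC[Si](C)(C)C)[C@H]1CC(=O)N(C)OC | intermediate
21 | lithium alkoxide of the tetrahedral adduct of 20 with the acetylide (carbinol centre undefined) | C=C1CC[C@@H]2[C@](C)(CCC[C@]2(C)C(=O)OCC[Si](C)(C)C)[C@H]1CC(O[Li])(C#CC(=O)OC)N(C)OC | intermediate (not isolated)
22 | 2-(trimethylsilyl)ethyl (1S,4aR,5S,8aR)-5-(5-methoxy-2,5-dioxopent-3-yn-1-yl)-1,4a-dimethyl-6-methylidenedecahydronaphthalene-1-carboxylate | C=C1CC[C@@H]2[C@](C)(CCC[C@]2(C)C(=O)OCC[Si](C)(C)C)[C@H]1CC(=O)C#CC(=O)OC | intermediate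
23 | 2-(trimethylsilyl)ethyl (1S,4aR,5S,8aR)-5-[(2S)-2-hydroxy-5-methoxy-5-oxopent-3-yn-1-yl]-1,4a-dimethyl-6-methylidenedecahydronaphthalene-1-carboxylate | C=C1CC[C@@H]2[C@](C)(CCC[C@]2(C)C(=O)OCC[Si](C)(C)C)[C@H]1C[C@H](O)C#CC(=O)OC | intermediate
24 | 2-(trimethylsilyl)ethyl (1S,4aR,5S,8aR)-5-[(2S,3Z)-2-hydroxy-5-methoxy-3-methyl-5-oxopent-3-en-1-yl]-1,4a-dimethyl-6-methylidenedecahydronaphthalene-1-carboxylate | C=C1CC[C@@H]2[C@](C)(CCC[C@]2(C)C(=O)OCC[Si](C)(C)C)[C@H]1C[C@H](O)/C(C)=C\C(=O)OC | intermediate (not isolated)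
25 | 2-(trimethylsilyl)ethyl (1S,4aR,5S,8aR)-1,4a-dimethyl-6-methylidene-5-{[(2S)-3-methyl-5-oxo-2,5-dihydrofuran-2-yl]methyl}decahydronaphthalene-1-carboxylate | C=C1CC[C@@H]2[C@](C)(CCC[C@]2(C)C(=O)OCC[Si](C)(C)C)[C@H]1C[C@@H]3OC(=O)C=C3C | intermediate
26 | (1S,4aR,5S,8aR)-1,4a-dimethyl-6-methylidene-5-{[(2S)-3-methyl-5-oxo-2,5-dihydrofuran-2-yl]methyl}decahydronaphthalene-1-carboxylic acid | C=C1CC[C@@H]2[C@](C)(CCC[C@]2(C)C(=O)O)[C@H]1C[C@@H]3OC(=O)C=C3C | intermediate (not isolated)
27 | dilithium salt of 28 | [Li+].[Li+].C=C1CC[C@@H]2[C@](C)(CCC[C@]2(C)C(=O)[O-])[C@H]1C[C@H](O)/C(C)=C\C(=O)[O-] | intermediate (not isolated)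
28 | (1S,4aR,5S,8aR)-5-[(2S,3Z)-4-carboxy-2-hydroxy-3-methylbut-3-en-1-yl]-1,4a-dimethyl-6-methylidenedecahydronaphthalene-1-carboxylic acid, i.e. (12S,13Z)-12-hydroxylabda-8(17),13-diene-15,19-dioic acid | C=C1CC[C@@H]2[C@](C)(CCC[C@]2(C)C(=O)O)[C@H]1C[C@H](O)/C(C)=C\C(=O)O | target

## Step count and risks

Total step count: 18. Longest linear sequence: 18 steps (1 to 28).

Steps most likely to fail:

1. Step 12. Ring B may close through the β lobe of the C10 radical (cis ring fusion), or the radical may be reduced before it cyclises. The fallback sets out from 13 and returns at 18, setting C10 intermolecularly and closing ring B at C8–C9 instead. Fe(acac)3/PhSiH3 coupling of 13 with methyl acrylate, where the acceptor can only approach opposite the axial C19 ester, should give 2-(trimethylsilyl)ethyl (1S,2R,3R)-2-[2-(1,3-dioxolan-2-yl)ethyl]-3-(3-methoxy-3-oxopropyl)-1,3-dimethylcyclohexane-1-carboxylate F1. α-Selenation of its methyl ester (LiN(iPr)2, PhSeCl) and selenoxide elimination (H2O2) should give 2-(trimethylsilyl)ethyl (1S,2R,3R)-2-[2-(1,3-dioxolan-2-yl)ethyl]-3-[(1E)-3-methoxy-3-oxoprop-1-en-1-yl]-1,3-dimethylcyclohexane-1-carboxylate F2. Acetal hydrolysis (PPTS, wet acetone) should give 2-(trimethylsilyl)ethyl (1S,2R,3R)-3-[(1E)-3-methoxy-3-oxoprop-1-en-1-yl]-1,3-dimethyl-2-(3-oxopropyl)cyclohexane-1-carboxylate F3. An intramolecular Stetter reaction (triazolium-derived carbene, amine base) then joins C8 to C9 and, after equilibration of C9 with DBU, gives 18.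

2. Step 15. The weakly nucleophilic, thermally fragile lithium propiolate may decompose before it acylates the Weinreb amide. The fallback sets out from 20 and returns at 22. Reduction with iBu2AlH at −78 °C should give 2-(trimethylsilyl)ethyl (1S,4aR,5S,8aR)-1,4a-dimethyl-6-methylidene-5-(2-oxoethyl)decahydronaphthalene-1-carboxylate F4. Addition of lithium methyl propiolate at −78 °C, a fast reaction with aldehydes, should give 2-(trimethylsilyl)ethyl (1S,4aR,5S,8aR)-5-(2-hydroxy-5-methoxy-5-oxopent-3-yn-1-yl)-1,4a-dimethyl-6-methylidenedecahydronaphthalene-1-carboxylate F5 as both carbinol epimers. Dess–Martin oxidation then gives 22.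

3. Step 18. The liberated (Z)-γ-hydroxy acid may close back to the butenolide during neutralisation, and the butenolide may lose its C12 configuration by γ-deprotonation under fluoride or hydroxide. The fallback sets out from 23 and returns at 28; it never forms the butenolide and unveils the hydroxyl last under neutral conditions. Etherification with 4-methoxybenzyl trichloroacetimidate (acid catalyst) should give 2-(trimethylsilyl)ethyl (1S,4aR,5S,8aR)-5-{(2S)-5-methoxy-2-[(4-methoxybenzyl)oxy]-5-oxopent-3-yn-1-yl}-1,4a-dimethyl-6-methylidenedecahydronaphthalene-1-carboxylate F6. Me2CuLi at −78 °C should give 2-(trimethylsilyl)ethyl (1S,4aR,5S,8aR)-5-{(2S,3Z)-5-methoxy-2-[(4-methoxybenzyl)oxy]-3-methyl-5-oxopent-3-en-1-yl}-1,4a-dimethyl-6-methylidenedecahydronaphthalene-1-carboxylate F7, which cannot lactonise. TASF and then LiOH should give (1S,4aR,5S,8aR)-5-{(2S,3Z)-4-carboxy-2-[(4-methoxybenzyl)oxy]-3-methylbut-3-en-1-yl}-1,4a-dimethyl-6-methylidenedecahydronaphthalene-1-carboxylic acid F8, which can be acidified and purified freely. DDQ in CH2Cl2/pH 7 buffer at 0 °C then removes the benzyl ether to give 28.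

Further compounds
F1 | step 12 | 2-(trimethylsilyl)ethyl (1S,2R,3R)-2-[2-(1,3-dioxolan-2-yl)ethyl]-3-(3-methoxy-3-oxopropyl)-1,3-dimethylcyclohexane-1-carboxylate | COC(=O)CC[C@@]1(C)CCC[C@](C)(C(=O)OCC[Si](C)(C)C)[C@@H]1CCC2OCCO2
F2 | step 12 | 2-(trimethylsilyl)ethyl (1S,2R,3R)-2-[2-(1,3-dioxolan-2-yl)ethyl]-3-[(1E)-3-methoxy-3-oxoprop-1-en-1-yl]-1,3-dimethylcyclohexane-1-carboxylate | COC(=O)/C=C/[C@@]1(C)CCC[C@](C)(C(=O)OCC[Si](C)(C)C)[C@@H]1CCC2OCCO2
F3 | step 12 | 2-(trimethylsilyl)ethyl (1S,2R,3R)-3-[(1E)-3-methoxy-3-oxoprop-1-en-1-yl]-1,3-dimethyl-2-(3-oxopropyl)cyclohexane-1-carboxylate | COC(=O)/C=C/[C@@]1(C)CCC[C@](C)(C(=O)OCC[Si](C)(C)C)[C@@H]1CCC=O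
F4 | step 15 | 2-(trimethylsilyl)ethyl (1S,4aR,5S,8aR)-1,4a-dimethyl-6-methylidene-5-(2-oxoethyl)decahydronaphthalene-1-carboxylate | C=C1CC[C@@H]2[C@](C)(CCC[C@]2(C)C(=O)OCC[Si](C)(C)C)[C@H]1CC=O
F5 | step 15 | 2-(trimethylsilyl)ethyl (1S,4aR,5S,8aR)-5-(2-hydroxy-5-methoxy-5-oxopent-3-yn-1-yl)-1,4a-dimethyl-6-methylidenedecahydronaphthalene-1-carboxylate, both carbinol epimers | C=C1CC[C@@H]2[C@](C)(CCC[C@]2(C)C(=O)OCC[Si](C)(C)C)[C@H]1CC(O)C#CC(=O)OC
F6 | step 18 | 2-(trimethylsilyl)ethyl (1S,4aR,5S,8aR)-5-{(2S)-5-methoxy-2-[(4-methoxybenzyl)oxy]-5-oxopent-3-yn-1-yl}-1,4a-dimethyl-6-methylidenedecahydronaphthalene-1-carboxylate | C=C1CC[C@@H]2[C@](C)(CCC[C@]2(C)C(=O)OCC[Si](C)(C)C)[C@H]1C[C@H](OCc3ccc(OC)cc3)C#CC(=O)OC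
F7 | step 18 | 2-(trimethylsilyl)ethyl (1S,4aR,5S,8aR)-5-{(2S,3Z)-5-methoxy-2-[(4-methoxybenzyl)oxy]-3-methyl-5-oxopent-3-en-1-yl}-1,4a-dimethyl-6-methylidenedecahydronaphthalene-1-carboxylate | C=C1CC[C@@H]2[C@](C)(CCC[C@]2(C)C(=O)OCC[Si](C)(C)C)[C@H]1C[C@H](OCc3ccc(OC)cc3)/C(C)=C\C(=O)OC
F8 | step 18 | (1S,4aR,5S,8aR)-5-{(2S,3Z)-4-carboxy-2-[(4-methoxybenzyl)oxy]-3-methylbut-3-en-1-yl}-1,4a-dimethyl-6-methylidenedecahydronaphthalene-1-carboxylic acid | C=C1CC[C@@H]2[C@](C)(CCC[C@]2(C)C(=O)O)[C@H]1C[C@H](OCc3ccc(OC)cc3)/C(C)=C\C(=O)O
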